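The share of target in target plus isomer of the product A (the selectivity) stays close between the two earlier runs: at 12.0 h it reads 56.6 % in the beta run and 54.8 % in the theta run, although starting material went from 0.0067 M to 0.015 M.

in all of them: catalyst 10 µM
- beta: starting material 0.0067 M; reagent 7 mM; run made earlier
- theta: starting material 0.015 M; reagent 7 mM; run made earlier
- flask: starting material 0.010 M; reagent 7.00 mM; time 15 h

| run | time / h | target / % | isomer of the product A / % |
|---|---|---|---|
| beta | 1.50 | 58.1 | 8.9 |
| beta | 4.00 | 56.9 | 17.8 |
| beta | 8.00 | 49.5 | 28.9 |
| beta | 12.0 | 44.7 | 34.3 |
| theta | 1.50 | 34.7 | 5.4 |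
| theta | 4.00 | 30.9 | 10.7 |
| theta | 8.00 | 25.7 | 16.9 |
| theta | 12.0 | 23.6 | 19.5 |

(scatter of a reading: 0.3 percentage points)

- share of target in target plus isomer of the product A at 40 s
- share of target in target plus isomer of the product A at 15 h

- the earlier runs were read with a standard deviation of 0.3 percentage points

Reagent and catalyst stood equal in both runs; charge them as written. Averaged over the two runs, the share reads 86.6 %, 75.2 %, 61.7 % and 55.7 % at the reading times.

My reckoning treats the last stretch as a small correction. The late slope, the fall of the share per hour between the last two readings, is 0.0152 /h as a fraction of one. Over the time from the last reading to 15 h it takes off 4.5 points, leaving my estimate of 51.1 % for this flask. The fall from 4.00 h to 8.00 h was larger than the next one, so treat my late estimate as a low end. The line through the two earliest readings, drawn back to 40 s, gives a low end of 93.4 %.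

The forecast says 95 % and 52.5 %, holding that “The decline fits relaxation toward a plateau”; my late figure lies 1.4 points below its figure.

The flask gives 97.5 % and 52.1 %; the later share lies 1 point above my estimate.

    starting material + reagent ⇌ target (K = 2000 /M, k = 5.00 /M/min)
    starting material + reagent ⇌ isomer of the product A (K = 2400 /M, k = 0.120 /M/min)
    catalyst ⇌ dormant form (K = 2.70, k = 0.0410 /min)
    target + catalyst ⇌ isomer of the product A + catalyst, rate k4*[catalyst]*[target] forward; the back reaction follows from the equilibrium constant (k = 470 /M/min)
    target ⇌ isomer of the product B (K = 0.100, k = 0.00690 /min)

The step between target and isomer of the product A carries c(catalyst) in its rate. Take the neighbouring flask with 6.0 × 10⁻⁶ M of catalyst, and let its clock run slower in proportion, so that 15 h there counts as 9.00 h on the clock of the runs. From the share at 8.00 h, the late slope takes off 1.5 points and leaves 60.2 %. That neighbouring flask gives 59.8 %, with target at 36.5 %.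

The data come from a simulation on assumed constants; noise was put on by code.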